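**Remark on the chemistry:** the target has no stereocentre and no stereogenic double bond, so it is achiral. "Single enantiomer" therefore sets no stereochemical task, and the route is planned for the constitution given by the SMILES.

**Numbering used throughout:** 1 octa-1,7-diene; 2 oct-7-enyl pinacol boronate; 3 4-bromo-2-methoxyphenol; 4 2-methoxy-4-(oct-7-en-1-yl)phenol; 5 2,6-dihydroxybenzaldehyde; 6 the target.

## Analysis of the target

Target 6 is an achiral 1,9-diarylnonan-1-one. A nine-carbon chain (C1 the ketone carbon, C2–C9 eight methylenes) links ring A, a 2,6-dihydroxyphenyl ring bonded through C1' to C1, with ring B, a 4-hydroxy-3-methoxyphenyl (guaiacyl) ring bonded through C1'' to C9. There is no stereochemical relationship to control; the problem is regiochemistry and functional-group economy. The hard feature is the acyl group on C1' between the hydroxyls on C2' and C6'. Electrophilic acylation of a resorcinol goes para to one hydroxyl and does not reach this position, so classical routes need a metalated, doubly protected ring A. The molecule has three free phenols of two kinds and one methyl ether on C3'' that must survive, which excludes any global dealkylation at the end. Ring B is an electron-rich p-alkylguaiacol that oxidants attack at C9–H (quinone methide) and electrophiles attack on the ring. The C2–C8 segment carries no handle. The feature that invites the chosen strategy is the C1 ketone with O2'–H ortho to it: this is the substitution pattern produced by hydroacylation of an alkene with a salicylaldehyde. The C1–C2 bond can therefore be made by adding a formyl C–H bond across a terminal alkene, with the ortho hydroxyl serving as the directing group and all phenols left free.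

## Retrosynthetic reasoning

**C1–C2 (6 ⇒ 4 + 5).** The bond between the carbonyl carbon and the first methylene is cut, giving aldehyde 5, which carries all of ring A and C1, and terminal alkene 4, which carries ring B and C2–C9. The cut is placed here, not at C1–C1', because ring A can then be bought with its 2,6-dioxygenation and its carbonyl carbon already in place, so the regiochemical problem of ring A never arises. The forward reaction must add the formyl C–H of 5 across the alkene of 4 with the acyl group going to the terminal carbon, in the presence of three unprotected phenols. A rhodium(I) catalyst bound to the phenoxide of 5 can do this. The formyl carbon then acts as an acyl nucleophile equivalent, a reversal of its normal polarity. The step is a pure addition and ends the synthesis.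

**C9–C1'' (4 ⇒ 2 + 3).** The aryl–methylene bond of 4 is cut, giving aryl bromide 3 and primary alkyl boronate 2. This places the only sp3–sp2 cross-coupling on a cheap, purchasable ring B and leaves the terminal alkene needed for the key step untouched. The forward reaction is an alkyl–aryl cross-coupling that must tolerate the free phenol of 3 and must not isomerise or arylate the alkene.

**C–B (2 ⇒ 1).** The boronate is taken back to the symmetric C8 diene 1. All eight methylenes C2–C9 of the target come from this one feedstock. One alkene terminus is hydroborated and becomes C9; the other is kept and becomes C2/C3 in the key step. The forward reaction has to hydroborate only one of two identical termini, which excess 1 and distillation should secure.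

## Alternatives that were turned down

**Alternative 1:** the textbook disconnection at C1–C1'. Directed ortho-lithiation of 1,3-dimethoxybenzene would give (2,6-dimethoxyphenyl)lithium A1, which would be acylated by Weinreb amide A2 to the trimethyl ether ketone A3; demethylation would follow.
- A3 carries three aryl methyl ethers, of which the two on C2' and C6' must be cleaved and the one on C3'' kept.
- Chelation-directed Lewis acids remove the first ortho methoxyl easily, but the resulting metal chelate deactivates the second; reagents strong enough for both also cleave the ring B ether.
- Acetal protecting groups solve this at the cost of further steps, and A2 itself needs a separate chain assembly and amide formation.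
- The count would be seven or more steps, most of them protection or functional-group adjustment, for a key step that forms one bond.
- The direct Friedel–Crafts version is not an option, because acylation of resorcinol goes to the carbon para to a hydroxyl.

**Alternative 2:** the biomimetic disconnection, with ring A traced back to cyclohexane-1,3-dione as a reduced tetraketide. Acid A4 would be O-acylated onto the dione, a cyanide- or DMAP-mediated O-to-C acyl shift would give triketone A5, and dehydrogenation would aromatise it.
- The aromatisation needs a stoichiometric oxidant or electrophile (a quinone, Hg(II), a halogen) while the molecule already contains ring B.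
- Such reagents attack a p-alkylguaiacol at C9–H or at C5'', so ring B would need protection and deprotection.
- A4 must be built first, and the route uses an oxidation-state detour (introduce ring A reduced, then oxidise).
- The count would be six to seven steps, and the chemoselectivity risk sits in the oxidation.

**Alternative 3:** an electrochemical disconnection at C7–C8. Mixed Kolbe electrolysis of the phenol-protected acids A6 (giving the C8/C9 arylethyl radical) and A7 (giving the C1–C7 keto-alkyl radical) would form the triacetate A8, to be deacetylated.
- Radical–radical coupling of two different carboxylates is statistical and gives three dimers.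
- Ring B is oxidised at the anode below the potential needed for carboxylate oxidation, even as its acetate.
- A7 already contains the 2-acylresorcinol, so the hardest feature of the target would have to be solved beforehand by one of the other routes.
- The electrolysis would then only form an unfunctionalised C–C bond, at a cost of more than seven steps.

Key step: step 3

## Route

Step 1
Reactants: 1 octa-1,7-diene
Product: 2 4,4,5,5-tetramethyl-2-(oct-7-en-1-yl)-1,3,2-dioxaborolane
Conditions: HBpin (1.0 equiv), 1 (4 equiv), [Ir(cod)Cl]2 (1.5 mol%), dppm (3 mol%), CH2Cl2, rt; excess 1 recovered, 2 distilled under vacuum
Reagents that add atoms: pinacolborane (4,4,5,5-tetramethyl-1,3,2-dioxaborolane), B1OC(C)(C)C(C)(C)O1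
Why: Iridium-catalysed anti-Markovnikov hydroboration of a terminal alkene with pinacolborane puts boron on the terminal carbon; the fourfold excess of the symmetric diene makes the mono-adduct the statistically favoured product, and the boiling-point gaps between 1, 2 and the bis-boronate should allow separation by distillation.

Step 2
Reactants: 2 4,4,5,5-tetramethyl-2-(oct-7-en-1-yl)-1,3,2-dioxaborolane, 3 4-bromo-2-methoxyphenol
Product: 4 2-methoxy-4-(oct-7-en-1-yl)phenol
Conditions: 2 (1.3 equiv), Pd(OAc)2 (2 mol%), SPhos (4 mol%), K3PO4 (3 equiv), toluene/H2O 10:1, 90 °C
Reagents that add atoms: none
Why: Suzuki–Miyaura sp3–sp2 cross-coupling of a primary alkyl pinacol boronate; the electron-rich biarylphosphine should drive oxidative addition into the electron-rich C–Br bond of the phenoxide form of 3 and make reductive elimination faster than β-hydride elimination, while aqueous phosphate activates the boronate and the terminal alkene stays a spectator.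

Step 3
Reactants: 4 2-methoxy-4-(oct-7-en-1-yl)phenol, 5 2,6-dihydroxybenzaldehyde
Product: 6 1-(2,6-dihydroxyphenyl)-9-(4-hydroxy-3-methoxyphenyl)nonan-1-one
Conditions: 4 (1.3 equiv), 5 (1.0 equiv), [Rh(cod)OMe]2 (2.5 mol%), bulky BINOL-derived phosphoramidite (racemic, 6 mol%), THF, 70 °C, Ar
Reagents that add atoms: none
Why: Rhodium(I)-catalysed intermolecular alkene hydroacylation; the closest known reaction type is the linear-selective coupling of salicylaldehydes with unactivated 1-alkenes under Rh–phosphoramidite catalysis. The Rh–OMe precatalyst deprotonates O2'–H of 5, the Rh phenoxide holds the metal beside the formyl C–H bond, and oxidative addition gives a five-membered acyl–Rh(III)–hydride chelate (Rh–O2'–C2'–C1'–C1). Alkene 4 inserts into Rh–H, C1–C2 reductive elimination releases the ketone, and proton exchange with fresh 5 frees 6. The formyl carbon, an electrophile in every classical route, acts here as an acyl nucleophile equivalent towards an unpolarised alkene. Linear over branched selectivity is needed: hydrometalation is expected to be reversible and reductive elimination slow, so the less hindered primary alkyl should be channelled to product, helped by the bulky phosphoramidite and by the O2' and O6' substituents flanking the acyl group. Hydroacylation must also outrun decarbonylation: the phenoxide chelate occupies the site that CO de-insertion needs, which is why the ortho hydroxyl of ring A is an asset here. Among the phenols, the twofold symmetry of ring A means either hydroxyl directs with the same result, O6'–H stays hydrogen-bonded to C1=O, and the guaiacol hydroxyl of 4 cannot chelate and should be a bystander. No ring is closed and no stereocentre is created; the step is a pure addition (C15H22O2 + C7H6O3 = C22H28O5) and should give 6 directly with all three phenols free.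

## Compound list

1 | octa-1,7-diene | C=CCCCCC=C | starting material
2 | 4,4,5,5-tetramethyl-2-(oct-7-en-1-yl)-1,3,2-dioxaborolane | C=CCCCCCCB1OC(C)(C)C(C)(C)O1 | intermediate
3 | 4-bromo-2-methoxyphenol | COc1cc(Br)ccc1O | starting material
4 | 2-methoxy-4-(oct-7-en-1-yl)phenol | COc1cc(CCCCCCC=C)ccc1O | intermediate
5 | 2,6-dihydroxybenzaldehyde | O=Cc1c(O)cccc1O | starting material
6 | 1-(2,6-dihydroxyphenyl)-9-(4-hydroxy-3-methoxyphenyl)nonan-1-one | COc1cc(CCCCCCCCC(=O)c2c(O)cccc2O)ccc1O | target

## Step count and risk

Total step count: 3. Longest linear sequence: 3 steps (1 → 2 → 4 → 6); 3 and 5 enter as purchased materials.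

**Step 3 (key step).** Three processes are most likely to go wrong.
- Chain-walking of the terminal alkene by reversible hydrometalation and β-hydride elimination would move 4 into internal alkenes that no longer react.
- Decarbonylation of the acyl–rhodium hydride would deactivate the catalyst as a rhodium carbonyl.
- The product, itself an o-hydroxyaryl ketone, could hold the metal as a chelate and slow turnover.

The excess of 4 and the phosphoramidite ligand are chosen against the first two; ligand and temperature would need adjustment on the real substrate.

The fallback sets out from 4 and comes back at 6, and moves the bond formation from C1–C2 to C1–C1'. Linear-selective hydroformylation of 4 (Rh(acac)(CO)2, Xantphos, CO/H2 1:1, toluene, 80 °C) should give 9-(4-hydroxy-3-methoxyphenyl)nonanal F1. Commercial 1,3-bis(methoxymethoxy)benzene is lithiated between its acetal groups (n-BuLi, THF, 0 °C) to [2,6-bis(methoxymethoxy)phenyl]lithium F2. Two equivalents of F2 are used: the first deprotonates the phenol of F1, the second adds to the aldehyde, and a water quench should give racemic 1-[2,6-bis(methoxymethoxy)phenyl]-9-(4-hydroxy-3-methoxyphenyl)nonan-1-ol F3. Activated MnO2 in CH2Cl2 should oxidise this doubly activated benzylic alcohol to 1-[2,6-bis(methoxymethoxy)phenyl]-9-(4-hydroxy-3-methoxyphenyl)nonan-1-one F4 without attacking ring B, which also removes the transient stereocentre. HCl in methanol at 40 °C then cleaves both acetals and gives 6.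

**Step 2.** Oxidative addition into the phenoxide-bearing, electron-rich C–Br bond and transmetalation of the alkyl pinacol boronate may both be slow. Protodeboronation, hydrodebromination, and palladium hydride-mediated migration or arylation of the terminal alkene would then compete.

The fallback sets out from 3 and comes back at 4, and uses no organoboron reagent and no base. It is a nickel-catalysed reductive cross-electrophile coupling of 3 with commercial 8-bromooct-1-ene (NiI2, 4,4'-di-tert-butyl-2,2'-bipyridine, Zn, NaI, DMPU, 60 °C). The aryl–nickel species captures the primary alkyl radical, and the method class tolerates acidic O–H groups. No new isolated compound arises.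

**Step 1.** Hydroboration at both termini and iridium hydride-mediated migration of the remaining double bond would cut the yield of 2 and contaminate it with isomers that distillation separates poorly.

The fallback sets out from 1 and comes back at 4, bypassing 2. Uncatalysed hydroboration of excess 1 with 9-BBN in THF (0 °C to rt) involves no metal hydride that can isomerise the alkene. It should give 9-(oct-7-en-1-yl)-9-borabicyclo[3.3.1]nonane F5, which is not isolated. After removal of excess 1 under vacuum, F5 is coupled in the same flask with 3 (Pd(dppf)Cl2, aqueous K3PO4, THF, 65 °C) to give 4. The more reactive B-alkyl-9-BBN also eases transmetalation.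

## Further compounds

F1 | step 3 | 9-(4-hydroxy-3-methoxyphenyl)nonanal | COc1cc(CCCCCCCCC=O)ccc1O
F2 | step 3 | [2,6-bis(methoxymethoxy)phenyl]lithium | [Li]c1c(OCOC)cccc1OCOC
F3 | step 3 | rac-1-[2,6-bis(methoxymethoxy)phenyl]-9-(4-hydroxy-3-methoxyphenyl)nonan-1-ol | COCOc1cccc(OCOC)c1C(O)CCCCCCCCc1ccc(O)c(OC)c1
F4 | step 3 | 1-[2,6-bis(methoxymethoxy)phenyl]-9-(4-hydroxy-3-methoxyphenyl)nonan-1-one | COCOc1cccc(OCOC)c1C(=O)CCCCCCCCc1ccc(O)c(OC)c1
F0 | step 2 | none | none
F5 | step 1 | 9-(oct-7-en-1-yl)-9-borabicyclo[3.3.1]nonane | C=CCCCCCCB1C2CCCC1CCC2
A1 | alternative 1 | (2,6-dimethoxyphenyl)lithium | [Li]c1c(OC)cccc1OC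
A2 | alternative 1 | 9-(4-hydroxy-3-methoxyphenyl)-N-methoxy-N-methylnonanamide | COc1cc(CCCCCCCCC(=O)N(C)OC)ccc1O
A3 | alternative 1 | 1-(2,6-dimethoxyphenyl)-9-(4-hydroxy-3-methoxyphenyl)nonan-1-one | COc1cc(CCCCCCCCC(=O)c2c(OC)cccc2OC)ccc1O
A4 | alternative 2 | 9-(4-hydroxy-3-methoxyphenyl)nonanoic acid | COc1cc(CCCCCCCCC(=O)O)ccc1O
A5 | alternative 2 | 3-hydroxy-2-[9-(4-hydroxy-3-methoxyphenyl)nonanoyl]cyclohex-2-en-1-one | COc1cc(CCCCCCCCC(=O)C2=C(O)CCCC2=O)ccc1O
A6 | alternative 3 | 3-(4-acetoxy-3-methoxyphenyl)propanoic acid | COc1cc(CCC(=O)O)ccc1OC(C)=O
A7 | alternative 3 | 8-(2,6-diacetoxyphenyl)-8-oxooctanoic acid | CC(=O)Oc1cccc(OC(C)=O)c1C(=O)CCCCCCC(=O)O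
A8 | alternative 3 | 1-(2,6-diacetoxyphenyl)-9-(4-acetoxy-3-methoxyphenyl)nonan-1-one | COc1cc(CCCCCCCCC(=O)c2c(OC(C)=O)cccc2OC(C)=O)ccc1OC(C)=O
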